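**Plan**

1. Retrosynthesis: the two benzyl ethers come off last. The C4–C4a bond and the C3–OH bond of the flavan-3-ol are then traced back together, through a 1,2-aryl shift, to the C3–C3a bond and the CH2–OMs group of a trans-2-aryl-3-(mesyloxymethyl)-2,3-dihydrobenzofuran.
2. Further cuts: the aryl–CH2CH2 bond at C5 (B-alkyl Suzuki–Miyaura), the C2–C3 bond of the dihydrobenzofuran (carbenoid C–H insertion), the benzylic ether C–O bond, and the aryl–CO bond (Friedel–Crafts).
3. Forward order: ring A is bought as an arene, acylated and freed at one oxygen; ring B is attached as its benzyl ether; the five-membered oxygen ring closes by C–H insertion; the bibenzyl chain is coupled on; the ester becomes CH2OMs; the oxygen ring then grows from five to six atoms; hydrogenolysis ends the route.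
4. Stereochemistry: C2 is set by the chiral dirhodium carboxylate catalyst in the C–H insertion; the ester carbon is equilibrated to 2,3-trans; the C3 hydroxyl is created with inversion during the ring enlargement, so (2R,3S) follows from the one catalyst-controlled centre.
5. Enabling feature: C4a of ring A lies ortho to the ring oxygen O1 and para to the 7-methoxy group. In the dihydrobenzofuran it is C3a and stands β to the exocyclic CH2–OMs, so it is a strong neighbouring group; the carbon it leaves is C3, exactly where the target carries its hydroxyl.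

Key step: step 9

Assumption 1: the sense of induction of the dirhodium catalyst is taken to give (2S) with the (R)-tert-leucinate ligand; should it prove opposite, the mirror-image catalyst is used and nothing else changes.
Assumption 2: 1-(benzyloxy)-3-ethenylbenzene (11) and 4-(benzyloxy)-3-methoxybenzyl chloride (5) are taken as purchasable; each is otherwise one routine step from 3-(benzyloxy)benzaldehyde or 4-(benzyloxy)-3-methoxybenzyl alcohol.

**Route**

Step 1
Reactants: 1 1-bromo-3,5-dimethoxybenzene; 2 methyl chlorooxoacetate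
Product: 4 methyl 2-(2-bromo-6-hydroxy-4-methoxyphenyl)-2-oxoacetate, via dimethoxy keto ester 3 (not isolated)
Conditions: AlCl3 (3 equiv), CH2Cl2, 0 °C → rt; MeOH quench, dilute HCl
Reagents that add atoms: none
Why: Friedel–Crafts acylation should occur ortho to bromine (para to one methoxy group, ortho to the other, less hindered than the position between the two methoxy groups), and the excess AlCl3 should then cleave only the methyl ether that can chelate to the new ketone (chelation-controlled ortho-demethylation), which frees the future O1 and keeps the future 7-OMe.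

Step 2
Reactants: 4 methyl 2-(2-bromo-6-hydroxy-4-methoxyphenyl)-2-oxoacetate; 5 4-(benzyloxy)-3-methoxybenzyl chloride
Product: 6 methyl 2-(2-{[4-(benzyloxy)-3-methoxyphenyl]methoxy}-6-bromo-4-methoxyphenyl)-2-oxoacetate
Conditions: K2CO3, NaI (cat.), DMF, 40 °C
Reagents that add atoms: none
Why: Williamson etherification of the acidic, hydrogen-bonded phenol with a reactive 4-alkoxybenzyl chloride under mild carbonate conditions should leave the keto ester untouched.

Step 3
Reactants: 6 methyl 2-(2-{[4-(benzyloxy)-3-methoxyphenyl]methoxy}-6-bromo-4-methoxyphenyl)-2-oxoacetate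
Product: 8 methyl 2-(2-{[4-(benzyloxy)-3-methoxyphenyl]methoxy}-6-bromo-4-methoxyphenyl)-2-diazoacetate, via tosylhydrazone 7 (not isolated)
Conditions: TsNHNH2, MeOH, 60 °C; then DBU, CH2Cl2, 0 °C → rt
Reagents that add atoms: p-toluenesulfonyl hydrazide, Cc1ccc(cc1)S(=O)(=O)NN
Why: Condensation of the electrophilic α-keto ester with the sulfonyl hydrazide followed by base-induced loss of sulfinate (Bamford–Stevens-type diazo formation) is the standard entry to aryldiazoacetates and uses no acid that could cleave the 4-alkoxybenzyl aryl ether.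

Step 4
Reactants: 8 methyl 2-(2-{[4-(benzyloxy)-3-methoxyphenyl]methoxy}-6-bromo-4-methoxyphenyl)-2-diazoacetate
Product: 9 methyl (2S,3R)-2-[4-(benzyloxy)-3-methoxyphenyl]-4-bromo-6-methoxy-2,3-dihydro-1-benzofuran-3-carboxylate (2,3-cis)
Conditions: Rh2(R-PTTL)4, dirhodium tetrakis[N-phthaloyl-(R)-tert-leucinate] (1 mol %), toluene, −60 °C
Reagents that add atoms: none
Why: Intramolecular 1,5 C–H insertion of the dirhodium carbenoid of the aryldiazoacetate into the benzylic C–H bond (activated by the ether oxygen and the electron-rich aryl group) should close the dihydrofuran ring, with the chiral carboxylate ligands choosing between the two enantiotopic hydrogens and so setting C2 as S, and with cis as the kinetic relation to the ester.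

Step 5
Reactants: 9 methyl (2S,3R)-2-[4-(benzyloxy)-3-methoxyphenyl]-4-bromo-6-methoxy-2,3-dihydro-1-benzofuran-3-carboxylate
Product: 10 methyl (2S,3S)-2-[4-(benzyloxy)-3-methoxyphenyl]-4-bromo-6-methoxy-2,3-dihydro-1-benzofuran-3-carboxylate (2,3-trans)
Conditions: NaOMe (0.3 equiv), MeOH–THF, 0 °C → rt
Reagents that add atoms: none
Why: Deprotonation α to the ester and reprotonation should equilibrate C3 to the thermodynamically preferred 2,3-trans isomer without touching C2, since ring opening of the ester enolate by β-elimination is a stereoelectronically disfavoured reverse 5-endo-trig process.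

Step 6
Reactants: 10 methyl (2S,3S)-2-[4-(benzyloxy)-3-methoxyphenyl]-4-bromo-6-methoxy-2,3-dihydro-1-benzofuran-3-carboxylate; 11 1-(benzyloxy)-3-ethenylbenzene
Product: 13 methyl (2S,3S)-2-[4-(benzyloxy)-3-methoxyphenyl]-4-{2-[3-(benzyloxy)phenyl]ethyl}-6-methoxy-2,3-dihydro-1-benzofuran-3-carboxylate, via alkylborane 12 (not isolated)
Conditions: 11, 9-BBN, THF, 0 °C → rt; then 10, Pd(OAc)2, SPhos, K3PO4 (aq), THF, 60 °C
Reagents that add atoms: none
Why: Anti-Markovnikov hydroboration of the styrene and B-alkyl Suzuki–Miyaura coupling with the aryl bromide should install the saturated two-carbon link directly, so that no alkene has to be hydrogenated beside the benzyl ethers and no stereocentre is touched.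

Step 7
Reactants: 13 methyl (2S,3S)-2-[4-(benzyloxy)-3-methoxyphenyl]-4-{2-[3-(benzyloxy)phenyl]ethyl}-6-methoxy-2,3-dihydro-1-benzofuran-3-carboxylate
Product: 14 [(2S,3R)-2-[4-(benzyloxy)-3-methoxyphenyl]-4-{2-[3-(benzyloxy)phenyl]ethyl}-6-methoxy-2,3-dihydro-1-benzofuran-3-yl]methanol
Conditions: LiAlH4, THF, 0 °C
Reagents that add atoms: none
Why: Hydride reduction of the ester to the primary alcohol should leave both stereocentres and the benzyl ethers untouched (the descriptor at C3 changes only because the substituent priorities change).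

Step 8
Reactants: 14 [(2S,3R)-2-[4-(benzyloxy)-3-methoxyphenyl]-4-{2-[3-(benzyloxy)phenyl]ethyl}-6-methoxy-2,3-dihydro-1-benzofuran-3-yl]methanol
Product: 15 [(2S,3R)-2-[4-(benzyloxy)-3-methoxyphenyl]-4-{2-[3-(benzyloxy)phenyl]ethyl}-6-methoxy-2,3-dihydro-1-benzofuran-3-yl]methyl methanesulfonate
Conditions: MsCl, Et3N, CH2Cl2, −20 °C
Reagents that add atoms: methanesulfonyl chloride, CS(=O)(=O)Cl
Why: Sulfonylation of the primary alcohol under cold, basic, non-ionising conditions should give the leaving group for the ring enlargement, and the mesylate is used without purification.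

Step 9
Reactants: 15 [(2S,3R)-2-[4-(benzyloxy)-3-methoxyphenyl]-4-{2-[3-(benzyloxy)phenyl]ethyl}-6-methoxy-2,3-dihydro-1-benzofuran-3-yl]methyl methanesulfonate
Product: 17 (2R,3S)-2-[4-(benzyloxy)-3-methoxyphenyl]-5-{2-[3-(benzyloxy)phenyl]ethyl}-7-methoxy-3,4-dihydro-2H-1-benzopyran-3-ol, via phenonium ion 16 (not isolated)
Conditions: (CF3)2CHOH–H2O (4:1), 2,6-lutidine (2 equiv), 45 °C
Reagents that add atoms: water, O
Why: Ionisation of the primary mesylate in the strongly ionising, weakly nucleophilic medium should be assisted by ring A: C3a, ortho to O1 and para to the 6-methoxy group, attacks the CH2 carbon from the rear (Ar1-3 participation, a 3-exo-tet closure of a spirocyclopropane) to give phenonium ion 16, whose charge rests on the two ring A oxygens. Water then opens the three-membered ring at the secondary carbon C3, whose bond to C3a is the one shared with the five-membered ring, so the oxygen heterocycle grows from five to six atoms by a Wagner–Meerwein 1,2-aryl shift; the chroman ring is thus formed by migration of the aryl carbon from C3 to the exocyclic carbon and not by an end-to-end cyclisation. The closest known reaction type is the aryl-assisted solvolysis of 2-arylethyl sulfonates through phenonium ions with stereospecific solvent capture, together with its ring-enlarging variants in benzo-fused cycloalkylmethyl sulfonates. The new stereocentre (C3 of the chroman) is substrate-controlled: water must enter anti to the departing C3–C3a bond, that is with inversion at C3, which with the untouched C2 centre translates the 2,3-trans dihydrobenzofuran into the 2,3-trans flavan-3-ol. The step needs opening at C3 and not at CH2 (attack at CH2 only returns alcohol 14, which can be recycled), capture by water and not proton loss (secured by the large excess of water and the lutidine buffer), and an intact benzylic C2–O1 bond (secured by the neutral medium and by the benzyl ether on the 4-oxygen of ring B, which blocks quinone methide formation).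

Step 10
Reactants: 17 (2R,3S)-2-[4-(benzyloxy)-3-methoxyphenyl]-5-{2-[3-(benzyloxy)phenyl]ethyl}-7-methoxy-3,4-dihydro-2H-1-benzopyran-3-ol
Product: 18 Shanciol B, (2R,3S)-2-(4-hydroxy-3-methoxyphenyl)-5-[2-(3-hydroxyphenyl)ethyl]-7-methoxy-3,4-dihydro-2H-1-benzopyran-3-ol
Conditions: H2 (1 atm), Pd(OH)2/C, EtOAc–MeOH, rt
Reagents that add atoms: none
Why: Hydrogenolysis of the two benzyl aryl ethers under mild neutral conditions, as practised on benzylated flavan-3-ols, should free both phenols without cleaving the benzylic C2–O1 bond or disturbing the stereocentres.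

**Compound list**

1 | 1-bromo-3,5-dimethoxybenzene | COc1cc(Br)cc(OC)c1 | starting material
2 | methyl chlorooxoacetate | COC(=O)C(=O)Cl | starting material
3 | methyl 2-(2-bromo-4,6-dimethoxyphenyl)-2-oxoacetate | COC(=O)C(=O)c1c(Br)cc(OC)cc1OC | intermediate
4 | methyl 2-(2-bromo-6-hydroxy-4-methoxyphenyl)-2-oxoacetate | COC(=O)C(=O)c1c(Br)cc(OC)cc1O | intermediate
5 | 4-(benzyloxy)-3-methoxybenzyl chloride | ClCc1ccc(OCc2ccccc2)c(OC)c1 | starting material
6 | methyl 2-(2-{[4-(benzyloxy)-3-methoxyphenyl]methoxy}-6-bromo-4-methoxyphenyl)-2-oxoacetate | COC(=O)C(=O)c1c(Br)cc(OC)cc1OCc1ccc(OCc2ccccc2)c(OC)c1 | intermediate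
7 | N-tosylhydrazone of 6 (C=N geometry not defined) | COC(=O)C(=NNS(=O)(=O)c1ccc(C)cc1)c1c(Br)cc(OC)cc1OCc1ccc(OCc2ccccc2)c(OC)c1 | intermediate
8 | methyl 2-(2-{[4-(benzyloxy)-3-methoxyphenyl]methoxy}-6-bromo-4-methoxyphenyl)-2-diazoacetate | COC(=O)C(=[N+]=[N-])c1c(Br)cc(OC)cc1OCc1ccc(OCc2ccccc2)c(OC)c1 | intermediate
9 | methyl (2S,3R)-2-[4-(benzyloxy)-3-methoxyphenyl]-4-bromo-6-methoxy-2,3-dihydro-1-benzofuran-3-carboxylate (cis) | COC(=O)[C@H]1[C@@H](c2ccc(OCc3ccccc3)c(OC)c2)Oc2cc(OC)cc(Br)c21 | intermediate
10 | methyl (2S,3S)-2-[4-(benzyloxy)-3-methoxyphenyl]-4-bromo-6-methoxy-2,3-dihydro-1-benzofuran-3-carboxylate (trans) | COC(=O)[C@@H]1[C@@H](c2ccc(OCc3ccccc3)c(OC)c2)Oc2cc(OC)cc(Br)c21 | intermediate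
11 | 1-(benzyloxy)-3-ethenylbenzene | C=Cc1cccc(OCc2ccccc2)c1 | starting material
12 | 9-{2-[3-(benzyloxy)phenyl]ethyl}-9-borabicyclo[3.3.1]nonane | C(Cc1cccc(OCc2ccccc2)c1)B1C2CCCC1CCC2 | intermediate
13 | methyl (2S,3S)-2-[4-(benzyloxy)-3-methoxyphenyl]-4-{2-[3-(benzyloxy)phenyl]ethyl}-6-methoxy-2,3-dihydro-1-benzofuran-3-carboxylate | COC(=O)[C@@H]1[C@@H](c2ccc(OCc3ccccc3)c(OC)c2)Oc2cc(OC)cc(CCc3cccc(OCc4ccccc4)c3)c21 | intermediate
14 | [(2S,3R)-2-[4-(benzyloxy)-3-methoxyphenyl]-4-{2-[3-(benzyloxy)phenyl]ethyl}-6-methoxy-2,3-dihydro-1-benzofuran-3-yl]methanol | OC[C@@H]1[C@@H](c2ccc(OCc3ccccc3)c(OC)c2)Oc2cc(OC)cc(CCc3cccc(OCc4ccccc4)c3)c21 | intermediate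
15 | methanesulfonate of 14 | CS(=O)(=O)OC[C@@H]1[C@@H](c2ccc(OCc3ccccc3)c(OC)c2)Oc2cc(OC)cc(CCc3cccc(OCc4ccccc4)c3)c21 | intermediate
16 | phenonium ion: spirocyclopropane in which the former C3a is bonded to C3 and to the former CH2OMs carbon, drawn with the charge on the methoxy oxygen of ring A | C[O+]=C1C=C(CCc2cccc(OCc3ccccc3)c2)[C@@]23C[C@@H]2[C@@H](c2ccc(OCc4ccccc4)c(OC)c2)OC3=C1 | intermediate
17 | (2R,3S)-2-[4-(benzyloxy)-3-methoxyphenyl]-5-{2-[3-(benzyloxy)phenyl]ethyl}-7-methoxy-3,4-dihydro-2H-1-benzopyran-3-ol | COc1cc(CCc2cccc(OCc3ccccc3)c2)c2c(c1)O[C@H](c1ccc(OCc3ccccc3)c(OC)c1)[C@@H](O)C2 | intermediate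
18 | Shanciol B | COc1cc(CCc2cccc(O)c2)c2c(c1)O[C@H](c1ccc(O)c(OC)c1)[C@@H](O)C2 | target

**Step count and risks**

Total steps: 10. Longest linear sequence: 10 steps (1 → 18).

Step 9 (ring enlargement). The bridged cation may lose a proton instead of taking up water, water may attack the primary carbon and return unrearranged material, or aryl participation may be slow because the five-membered ring holds C3 near the plane of ring A. Fallback: the fallback sets out from mesylate 15. The rearrangement is run without water ((CF3)2CHOH, 2,6-di-tert-butylpyridine, 50 °C), so that the rearranged cation sheds a proton from C4 and gives the ring-enlarged (2S)-2-[4-(benzyloxy)-3-methoxyphenyl]-5-{2-[3-(benzyloxy)phenyl]ethyl}-7-methoxy-2H-1-benzopyran F1. Only this C3=C4 isomer keeps the C2 centre. Hydroboration–oxidation (BH3·SMe2, THF, 0 °C; NaOH, H2O2) should then place boron on C3 from the face anti to the C2 aryl group, so that C3 is set by the reagent approach and not by capture of the cation. The fallback comes back to the route at 17.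

Step 4 (C–H insertion). Facial selectivity or cis preference may be poor because the carbenoid carbon is flanked by two ortho substituents and is twisted out of conjugation with ring A. Fallback: the fallback sets out from diazo ester 8. The insertion is run with achiral dirhodium tetraacetate Rh2(OAc)4 and the crude product is equilibrated with NaOMe. This gives 9 together with the mirror-image cis ester methyl (2R,3S)-2-[4-(benzyloxy)-3-methoxyphenyl]-4-bromo-6-methoxy-2,3-dihydro-1-benzofuran-3-carboxylate F2, and then 10 together with the mirror-image trans ester methyl (2R,3R)-2-[4-(benzyloxy)-3-methoxyphenyl]-4-bromo-6-methoxy-2,3-dihydro-1-benzofuran-3-carboxylate F3. The racemic trans ester is resolved by preparative chromatography on a chiral stationary phase, so the absolute configuration comes from resolution instead of asymmetric induction. The fallback comes back to the route at 10.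

Step 3 (diazo ester formation). Condensation at the ketone between two ortho substituents may be slow or incomplete, and forcing it may cleave the acid-labile 4-alkoxybenzyl aryl ether. Fallback: the fallback sets out from keto ester 6. The smaller nucleophile hydrazine hydrate (EtOH, 0 °C → rt) should give the free hydrazone methyl 2-(2-{[4-(benzyloxy)-3-methoxyphenyl]methoxy}-6-bromo-4-methoxyphenyl)-2-hydrazinylideneacetate F4, which is dehydrogenated with MnO2 (CH2Cl2, rt), so the diazo group arises by oxidation instead of sulfinate elimination. The fallback comes back to the route at 8.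

**Further compounds**

F1 | step 9 | (2S)-2-[4-(benzyloxy)-3-methoxyphenyl]-5-{2-[3-(benzyloxy)phenyl]ethyl}-7-methoxy-2H-1-benzopyran | COc1cc(CCc2cccc(OCc3ccccc3)c2)c2c(c1)O[C@H](c1ccc(OCc3ccccc3)c(OC)c1)C=C2
F2 | step 4 | methyl (2R,3S)-2-[4-(benzyloxy)-3-methoxyphenyl]-4-bromo-6-methoxy-2,3-dihydro-1-benzofuran-3-carboxylate | COC(=O)[C@@H]1[C@H](c2ccc(OCc3ccccc3)c(OC)c2)Oc2cc(OC)cc(Br)c21
F3 | step 4 | methyl (2R,3R)-2-[4-(benzyloxy)-3-methoxyphenyl]-4-bromo-6-methoxy-2,3-dihydro-1-benzofuran-3-carboxylate | COC(=O)[C@H]1[C@H](c2ccc(OCc3ccccc3)c(OC)c2)Oc2cc(OC)cc(Br)c21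
F4 | step 3 | methyl 2-(2-{[4-(benzyloxy)-3-methoxyphenyl]methoxy}-6-bromo-4-methoxyphenyl)-2-hydrazinylideneacetate | COC(=O)C(=NN)c1c(Br)cc(OC)cc1OCc1ccc(OCc2ccccc2)c(OC)c1
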